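The bicyclo[2.2.2]octene is opened by a retro-Diels–Alder cut into (R)-α-phellandrene and (+)-altholactone. Everything then rests on the oxolane ring of altholactone (O1, C2, C3, C3a, C7a), which is grown from an oxirane. A copper-catalysed vinyl-oxirane-to-2,5-dihydrofuran rearrangement shifts O1 from the cinnamylic carbon to the benzylic alkene terminus. In one operation it enlarges the three-membered ring by two carbons, sets C2 cis to the C7a side chain and leaves a C3=C3a alkene where the trans C3–OH/C3a–O pair is needed. The precursor is an enantiopure trans-oxirane bearing an (E)-styryl and a (Z)-acrylate arm. The step exploits the benzylic, formerly allylic O1–C2 bond and the 2,5-cis pattern.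

Key step: step 5

Remark: the locants O1, C2, C3, C3a, C5, C6, C7 and C7a follow the furo[3,2-b]pyran-5-one numbering of altholactone and denote the same atoms in every compound. Compounds 1, 5 and 10 are taken to be commercial.

Step 1
Reactants: 1 (2E,4E)-5-phenylpenta-2,4-dienal
Product: 2 (2E,4E)-5-phenylpenta-2,4-dien-1-ol
Conditions: NaBH4, MeOH, 0 °C
Reagents that add atoms: none
Why: Borohydride 1,2-reduction of a conjugated aldehyde is fast, leaves the diene untouched and creates no stereocentre.

Step 2
Reactants: 2 (2E,4E)-5-phenylpenta-2,4-dien-1-ol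
Product: 3 [(2S,3S)-3-[(E)-2-phenylethenyl]oxiran-2-yl]methanol
Conditions: Ti(OiPr)4 (10 mol%), L-(+)-diisopropyl tartrate (12 mol%), tBuOOH (anhydrous), 4 Å molecular sieves, CH2Cl2, −20 °C
Reagents that add atoms: tert-butyl hydroperoxide, CC(C)(C)OO
Why: The Sharpless asymmetric epoxidation touches only the alkene next to the carbinol, and the L-(+)-tartrate delivers oxygen to the face that gives the (2S,3S) trans-epoxy alcohol (same sense as for cinnamyl alcohol), which sets C7a and C3a, while the catalytic low-temperature protocol spares the acid-labile styryl oxirane.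

Step 3
Reactants: 3 [(2S,3S)-3-[(E)-2-phenylethenyl]oxiran-2-yl]methanol
Product: 4 (2R,3S)-3-[(E)-2-phenylethenyl]oxirane-2-carbaldehyde
Conditions: nPr4N[RuO4] (5 mol%), N-methylmorpholine N-oxide, 4 Å molecular sieves, CH2Cl2, rt
Reagents that add atoms: none
Why: The Ley–Griffith oxidation is neutral and stops at the aldehyde, so the oxirane and both stereocentres are untouched (the descriptor at the aldehyde-bearing carbon changes only through the priority rules).

Step 4
Reactants: 4 (2R,3S)-3-[(E)-2-phenylethenyl]oxirane-2-carbaldehyde; 5 methyl bis(2,2,2-trifluoroethyl)phosphonoacetate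
Product: 6 methyl (2Z)-3-{(2S,3S)-3-[(E)-2-phenylethenyl]oxiran-2-yl}prop-2-enoate
Conditions: 5, KN(SiMe3)2, 18-crown-6, THF, −78 °C; then 4
Reagents that add atoms: none
Why: In the Still–Gennari variant of the Horner–Wadsworth–Emmons olefination the electron-poor phosphonate eliminates rapidly and irreversibly from the kinetic adduct and gives the Z-enoate needed for later lactonisation, and at −78 °C the epoxy aldehyde is not epimerised.

Step 5
Reactants: 6 methyl (2Z)-3-{(2S,3S)-3-[(E)-2-phenylethenyl]oxiran-2-yl}prop-2-enoate
Product: 7 methyl (2Z)-3-[(2R,5S)-5-phenyl-2,5-dihydrofuran-2-yl]prop-2-enoate (2,5-cis)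
Conditions: Cu(hfacac)2 [copper bis(1,1,1,5,5,5-hexafluoroacetylacetonate)] (5 mol%), degassed toluene, 100 °C, sealed tube
Reagents that add atoms: none
Why: This is the copper-catalysed rearrangement of a vinyl oxirane to a 2,5-dihydrofuran, a formal suprafacial [1,3] shift of oxygen: the electron-poor copper centre binds the oxirane oxygen, inserts into the cinnamylic C3a–O1 bond, moves along the same face of the allyl unit to the benzylic terminus and closes the O1–C2 bond there by reductive elimination while the alkene moves to C3=C3a. The only ring closed is the five-membered one, formally a 5-endo-trig attack of the alkoxide oxygen on the terminus of the s-cis allyl unit, so that the three-membered ring O1/C7a/C3a is enlarged by C3 and C2. C7a keeps its C–O bond and therefore its configuration from the Sharpless step. The new benzylic stereocentre C2 is controlled by chirality transfer from the oxirane: oxygen leaves and returns on the same face of the allyl unit, and for a trans-oxirane with an E-alkene this geometry is expected to give the 2,5-cis product. The step needs selectivity between the two alkenyl arms, which the substrate secures because cleavage on the styryl side gives a phenyl-stabilised allyl unit whereas cleavage on the acrylate side is opposed by the ester, and the trans arrangement of the arms excludes a Cope rearrangement to a dihydrooxepine. Neutral, base-free and oxygen-free conditions are chosen because the product is a skipped diene that could isomerise to an aromatic furan.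

Step 6
Reactants: 7 methyl (2Z)-3-[(2R,5S)-5-phenyl-2,5-dihydrofuran-2-yl]prop-2-enoate
Product: 9 (+)-altholactone, via epoxy ester 8 (not isolated)
Conditions: mCPBA, CH2Cl2, 0 °C to rt; then CF3CO2H, H2O, 0 °C to rt
Reagents that add atoms: mCPBA, OOC(=O)c1cccc(Cl)c1; water, O
Why: The Prilezhaev epoxidation takes the more electron-rich ring alkene on the face anti to the two cis substituents, and acid then triggers a 6-exo-tet opening at C3a by the ester carbonyl oxygen with inversion (water hydrolyses the resulting alkoxycarbenium ion and methanol leaves), which places the C3a–O bond cis to the side chain and leaves the C3–OH trans to the phenyl group.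

Step 7
Reactants: 9 (+)-altholactone; 10 (R)-(−)-α-phellandrene
Product: 11 target
Conditions: 10 (10 equiv), 2,6-di-tert-butyl-4-methylphenol (cat.), toluene, 130 °C, sealed tube
Reagents that add atoms: none
Why: In this normal-electron-demand Diels–Alder reaction all four new stereocentres follow from matched preferences: the diene reacts on the face anti to its isopropyl group, the lactone alkene on its convex face (anti to O1 at C7a), the lactone carbonyl lies endo under the diene, and the "para" rule joins C7 (β-carbon) to the diene terminus next to the methyl-bearing carbon and C6 to the terminus next to CH(iPr).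

Compound list
1 | (2E,4E)-5-phenylpenta-2,4-dienal | O=C/C=C/C=C/c1ccccc1 | starting material
2 | (2E,4E)-5-phenylpenta-2,4-dien-1-ol | OC/C=C/C=C/c1ccccc1 | intermediate
3 | [(2S,3S)-3-[(E)-2-phenylethenyl]oxiran-2-yl]methanol | OC[C@@H]1O[C@H]1/C=C/c2ccccc2 | intermediate
4 | (2R,3S)-3-[(E)-2-phenylethenyl]oxirane-2-carbaldehyde | O=C[C@@H]1O[C@H]1/C=C/c2ccccc2 | intermediate
5 | methyl bis(2,2,2-trifluoroethyl)phosphonoacetate | COC(=O)CP(=O)(OCC(F)(F)F)OCC(F)(F)F | starting material
6 | methyl (2Z)-3-{(2S,3S)-3-[(E)-2-phenylethenyl]oxiran-2-yl}prop-2-enoate | COC(=O)/C=C\[C@@H]1O[C@H]1/C=C/c2ccccc2 | intermediate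
7 | methyl (2Z)-3-[(2R,5S)-5-phenyl-2,5-dihydrofuran-2-yl]prop-2-enoate (2,5-cis) | COC(=O)/C=C\[C@H]1C=C[C@@H](c2ccccc2)O1 | intermediate
8 | methyl (2Z)-3-[(1S,2S,4R,5R)-4-phenyl-3,6-dioxabicyclo[3.1.0]hexan-2-yl]prop-2-enoate (oxirane anti to phenyl and side chain) | COC(=O)/C=C\[C@@H]1O[C@H](c2ccccc2)[C@H]3O[C@H]31 | intermediate
9 | (+)-altholactone, (2R,3R,3aS,7aS)-3-hydroxy-2-phenyl-2,3,3a,7a-tetrahydro-5H-furo[3,2-b]pyran-5-one | O=C1C=C[C@@H]2O[C@H](c3ccccc3)[C@@H](O)[C@@H]2O1 | intermediate
10 | (R)-(−)-α-phellandrene, (5R)-2-methyl-5-(propan-2-yl)cyclohexa-1,3-diene | CC1=CC[C@H](C(C)C)C=C1 | starting material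
11 | endo, "para" [4+2] adduct of 9 and 10: a bicyclo[2.2.2]octene fused through C6 and C7 to the δ-lactone. C6 sits on the bridgehead next to CH(iPr) and C7 on the bridgehead next to C(Me)=. Both new bonds lie on the face of H-3a/H-7a, and the lactone ring and the isopropyl group are both syn to the C=C bridge | CC1=C[C@@H]2[C@@H]3C(=O)O[C@H]4[C@H](O)[C@@H](c5ccccc5)O[C@H]4[C@@H]3[C@H]1C[C@@H]2C(C)C | target

Total step count: 7. Longest linear sequence: 7 steps (1 to 11).

Steps most likely to fail

Step 5. The risks are opening of the oxirane on the acrylate side, loss of stereochemical fidelity if the cinnamyl unit escapes as a free cation or the benzylic ether re-ionises, a hydride shift to a carbonyl group, and isomerisation of the skipped diene to an aromatic ring on heating. The fallback sets out from 3 and comes back at 8. The ring enlargement is run before the acrylate exists, so the oxirane carries one alkenyl arm only and the skipped diene never forms. Alcohol 3 is silylated (TBSCl, imidazole, DMF) to the silyl ether F1, which is rearranged with Cu(hfacac)2 in toluene to the cis-dihydrofuran F2. Epoxidation with mCPBA anti to both substituents gives the epoxide F3, Bu4NF frees the alcohol F4, and nPr4N[RuO4]/N-methylmorpholine N-oxide gives the aldehyde F5. Still–Gennari olefination with 5 then gives 8, which is isolated here and lactonised with CF3CO2H/H2O as in the second half of step 6.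

Step 7. The risks are sluggish cycloaddition of the weakly activated lactone alkene, thermal [1,5]-hydrogen shifts in the diene at the temperature needed, and erosion of endo and regiochemical control. The fallback sets out from 9 and comes back at 11. The thermal reaction is replaced by a Lewis-acid-activated one on a protected dienophile. Compound 9 is silylated (TBSOTf, 2,6-lutidine, CH2Cl2) to the silyl ether F6. The cycloaddition with 10 is run with Me2AlCl in CH2Cl2 at −40 to 0 °C (the aluminium binds the lactone carbonyl and also scavenges protons) to give the silylated adduct F7, and HF·pyridine in THF releases 11.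

Step 6. The risks are slow epoxidation of an alkene deactivated by two allylic C–O bonds, acid-induced isomerisation of the skipped diene before it is oxidised, and intermolecular instead of intramolecular opening of the oxirane. The fallback sets out from 7 and comes back at 9. Epoxidation and opening are replaced by syn-dihydroxylation and an inverting lactonisation. OsO4 (cat.)/N-methylmorpholine N-oxide adds to the ring alkene anti to both substituents and gives the cis-diol ester F8, and Me3SnOH in 1,2-dichloroethane cleaves the ester under neutral conditions to the dihydroxy acid F9. An intramolecular Mitsunobu reaction (PPh3, diisopropyl azodicarboxylate, THF) closes the lactone. Only the activated C3a–OH can be reached by the tethered carboxylate, and its displacement with inversion gives 9.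

Further compounds
F1 | step 5 | tert-butyl(dimethyl){[(2S,3S)-3-[(E)-2-phenylethenyl]oxiran-2-yl]methoxy}silane | CC(C)(C)[Si](C)(C)OC[C@@H]1O[C@H]1/C=C/c2ccccc2
F2 | step 5 | tert-butyl(dimethyl){[(2R,5S)-5-phenyl-2,5-dihydrofuran-2-yl]methoxy}silane (2,5-cis) | CC(C)(C)[Si](C)(C)OC[C@H]1C=C[C@@H](c2ccccc2)O1
F3 | step 5 | tert-butyl(dimethyl){[(1S,2S,4R,5R)-4-phenyl-3,6-dioxabicyclo[3.1.0]hexan-2-yl]methoxy}silane | CC(C)(C)[Si](C)(C)OC[C@@H]1O[C@H](c2ccccc2)[C@H]3O[C@H]31
F4 | step 5 | [(1S,2S,4R,5R)-4-phenyl-3,6-dioxabicyclo[3.1.0]hexan-2-yl]methanol | OC[C@@H]1O[C@H](c2ccccc2)[C@H]3O[C@H]31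
F5 | step 5 | (1R,2R,4R,5R)-4-phenyl-3,6-dioxabicyclo[3.1.0]hexane-2-carbaldehyde | O=C[C@@H]1O[C@H](c2ccccc2)[C@H]3O[C@H]31
F6 | step 7 | O-tert-butyldimethylsilyl ether of 9 at the C3 hydroxyl (configuration as in 9) | O=C1C=C[C@@H]2O[C@H](c3ccccc3)[C@@H](O[Si](C)(C)C(C)(C)C)[C@@H]2O1
F7 | step 7 | O-tert-butyldimethylsilyl ether of 11 at the C3 hydroxyl (configuration as in 11) | CC1=C[C@@H]2[C@@H]3C(=O)O[C@H]4[C@H](O[Si](C)(C)C(C)(C)C)[C@@H](c5ccccc5)O[C@H]4[C@@H]3[C@H]1C[C@@H]2C(C)C
F8 | step 6 | methyl (2Z)-3-[(2S,3R,4S,5R)-3,4-dihydroxy-5-phenyloxolan-2-yl]prop-2-enoate | COC(=O)/C=C\[C@@H]1O[C@H](c2ccccc2)[C@@H](O)[C@H]1O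
F9 | step 6 | (2Z)-3-[(2S,3R,4S,5R)-3,4-dihydroxy-5-phenyloxolan-2-yl]prop-2-enoic acid | OC(=O)/C=C\[C@@H]1O[C@H](c2ccccc2)[C@@H](O)[C@H]1O
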